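# Proposed total synthesis of CNP0284886.1 (iridal-type triol-enal), single enantiomer

Ring locants used throughout: C1 = quaternary carbon (CH2OH and homofarnesyl chain), C2 = CH bearing the 3-hydroxypropyl arm, C3 = sp2 carbon of the exocyclic enal, C4 and C5 = CH2, C6 = C(OH)CH3. Target descriptors: C1 S, C2 R, C6 S, enal Z, chain all-E.

## The problem

The target is one cyclohexane in which every stereochemical problem sits on the contiguous triad C6–C1–C2 and on the C3 olefin. C1 is an all-carbon quaternary centre flanked by a tertiary alcohol (C6) and a tertiary CH (C2), and the three oxygenated arms (C6–OH, C1–CH2OH, C2–(CH2)3OH) are all cis. The two exocyclic groups on C1 are primary alkyl arms of nearly equal size, so C1 cannot be set by steric differentiation and, once set, does not bias C2 or C6 reliably; the relations must come from a bond-forming event that transfers chirality. The enal is tetrasubstituted, exocyclic and Z (CHO syn to C2), is A(1,3)-strained, isomerises easily, and has no neighbour that would dictate its geometry in an intermolecular olefination. The all-E triene chain excludes ozone, halonium ions, strong acid and hydrogenation once it is in place, so it should be joined late by a stereoretentive sp3–sp2 coupling. A carbonyl on C1 next to the C6 tertiary alkoxide is an aldol array open to retro-aldol cleavage, and the final triol-enal is the ring-chain tautomer of a seven-membered lactol. The feature that makes the key step possible: the hydroxymethyl carbon on C1, C1, C6, C5 and C4 form a five-carbon chain that closes through an oxygen on C4 to a δ-lactone in which C6 (CH3, OH) is the β-carbon (a mevalonolactone-type ring), while C4–C3=C2 is an allyl unit, so the lactone enolate carbon C1 and C2 are the termini of an O-allyl ketene acetal. Hence the ring bond C1–C2, the one flanked by the whole triad, can be made by a [3,3] shift that contracts the lactone to the carbocycle, and the same hydroxymethyl oxygen can later tie the aldehyde carbon into a ring to fix the Z geometry.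

## Retrosynthesis

**29 ⇒ 28 ⇒ 27 (no C–C cut).** The triol-enal 29 is the reduced, ring-opened form of the seven-membered lactone 28, in which the C1 hydroxymethyl oxygen is acylated by the enoic acid. In that ring the carbonyl carbon can only lie syn to C2, which is the required Z geometry. The forward steps are fluoride desilylation of 27 and a partial lactone reduction, so the sensitive enal appears last.

**27 ⇒ 26 (cut C3=C(CH3)).** An intramolecular Horner–Wadsworth–Emmons reaction of keto phosphonate 26 closes the unsaturated lactone. The neighbouring cut, an intermolecular olefination of the C3 ketone, has no element to control E/Z at a tetrasubstituted olefin. The precursor is a monocyclic keto ester; the forward reaction must bring a stabilised carbanion onto an α-branched ketone, which the tether assists.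

**26 ⇒ 25 ⇒ 23 + 24 ⇒ 22 (functional-group changes).** The ketone comes from the C3 carbinol of 25, the phosphonate ester from the primary hydroxyl of diol 23 and acid 24. Diol 23 comes from hydride reduction of the bridged γ-lactone 22, which stores the C1 hydroxymethyl and the C3 oxygen as one group.

**22 ⇒ 15 + 20 (cut C2'–C3' of the side chain).** Hydroboration of the C1 vinyl group of 15 and B-alkyl Suzuki coupling with alkenyl iodide 20 brings in 14 of the 30 carbons with all three olefin geometries fixed. Alkylation with a homofarnesyl halide would have to form a neopentyl bond, and a Wittig approach gives no E control at a trisubstituted olefin. The coupling is placed after the steps that use iodine and tin radicals.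

**15 ⇒ 14 ⇒ 13 (cut C3–O).** The carboxyl on C1 of acid 13 delivers oxygen to C3 by iodolactonisation (14), which distinguishes C3 from C4 where no intermolecular reagent would; the iodine is then removed.

**13 ⇒ 11 ⇒ 10 (cut the ring bond C1–C2; key step).** Acid 13 is the [3,3] product of the silyl ketene acetal 11 of δ-lactone 10. This cut is preferred to C1–C6 (an aldol onto a quaternary centre, reversible) and to the exocyclic C1 bonds (no facial bias), because one suprafacial shift through an enforced boat sets C1 and C2 relative to C6. The precursor 10 is a monocyclic lactone whose two controlling centres are a secondary allylic C–O (C4 of the future ring) and the carbinol C6; the first is consumed in the shift. The forward reaction must form a quaternary centre at the α-carbon of a β-silyloxy lactone without elimination.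

**10 ⇒ 9 ⇒ 7 + 8 (cut C1–C6 and the ester C–O).** An intramolecular Reformatsky reaction of the 4-bromocrotonate 9 closes the lactone, sets C6 by 1,3-induction from the allylic carbinol, and leaves a vinyl group on C1 (from the γ-carbon of the crotonate) as the handle for the chain. Ester 9 comes from β-hydroxy ketone 7 and acid 8.

**7 ⇒ 4 + 5; 4 ⇒ 2 + 3; 2 ⇒ 1.** The only stereocentre that needs an external source of chirality is the carbinol of 7, set by a catalytic enantioselective acetone-aldol addition of 2-methoxypropene 5 (via enol ether 6) to enal 4. Enal 4 comes from cross-metathesis of silyl ether 2 (from pentenol 1) with crotonaldehyde 3.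

**20 ⇒ 18 ⇒ 16.** Alkenyl iodide 20 comes from carboalumination–iodination of enyne 18 (via alane 19), itself made from (E)-geranylacetone 16 through enol phosphate 17.

## Roads not taken

**Alternative 1:** (the most obvious) Cut the two exocyclic bonds C2–propyl and C1–chain. Forward key step: copper-mediated conjugate addition of a 3-silyloxypropyl nucleophile to the enone ester A1 with trapping of the enolate by homofarnesyl iodide to give the trans keto ester A2, then methyl addition to the C6 ketone, ester reduction and olefination at C3. The chosen plan is better for four reasons.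
- The alkylation must form the quaternary centre with an unactivated homoallylic iodide.
- The methyl addition must distinguish ketone faces defined only by CO2Me versus CH2R on C1, and it passes through a β-alkoxide ester prone to retro-aldol cleavage.
- The absolute configuration needs an enantioselective conjugate addition to a hindered, doubly activated enone.
- Nothing controls the enal geometry.

Three independent weak selections are replaced in the chosen plan by one chirality-transferring step.

**Alternative 2:** Chiral pool: the ring with its C6 methyl and the three-carbon branch on C3 is a p-menthane, so (S)-carvone maps onto ten carbons. Cut the C1–CH2OH bond. Forward key step: [2,3]-Wittig–Still rearrangement of stannylmethyl ether A4, reached from trans-6-allylcarvone A3 by 1,2-addition of the chain organolithium, oxidative transposition, reduction and inversion. The chosen plan is better for three reasons.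
- The controlling carvone centre must be destroyed to make the enal, and isomerising an isopropenyl group into a tetrasubstituted Z-enal has no control element and requires allylic oxidation in the presence of the polyene.
- The allyl group must be hydroborated beside an isopropenyl group and three chain olefins.
- The C6 alcohol must still be set on a trisubstituted ring olefin, and the run-up to A4 alone is as long as the whole route to 13.

**Alternative 3:** Cut C1–C2 and a bond of a temporary second ring. Forward key step: type-1 intramolecular Diels–Alder reaction of trienone A5 to the cis-octalone A6, whose ozonolysis unveils the one-carbon arm on C1 and the three-carbon arm on C2, cis by ring fusion. The chosen plan is better for four reasons.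
- In A5 the allylic quaternary carbinol (CH3 versus OSi) gives no reliable facial control, so the C6 relation is uncertain.
- The reacting diene terminus is 1,1-disubstituted and therefore slow.
- The ozonolysis forbids the presence of the chain and leaves two aldehydes to be differentiated.
- The enal geometry is not addressed.

The chosen plan forms the same C1–C2 bond inside a ring that already holds C6 in a defined relation.

Key step: step 6

## Assumptions

Assumption: the antipode of the Ti aldol catalyst that delivers the (4R)-carbinol 7 is used; either ligand antipode is accessible, so the sense of induction can be matched.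
Assumption: lactone 10 is carried as the mixture of C3 epimers, since both give the same ketene acetal 11.
Assumption: the target is taken as the open triol-enal as drawn, the ring-chain tautomer of its seven-membered lactol.

## Steps

Step 1
Reactants: 1 pent-4-en-1-ol
Product: 2 tert-butyl(pent-4-en-1-yloxy)diphenylsilane
Conditions: TBDPSCl, imidazole, CH2Cl2, 0 °C to rt
Reagents that add atoms: tert-butyl(chloro)diphenylsilane (TBDPSCl), CC(C)(C)[Si](Cl)(c1ccccc1)c1ccccc1
Why: Standard silylation of a primary alcohol; the TBDPS ether should survive Lewis acid, SmI2, iodine, tin hydride, hydride and base until step 16.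

Step 2
Reactants: 2 tert-butyl(pent-4-en-1-yloxy)diphenylsilane; 3 (E)-but-2-enal
Product: 4 (E)-6-[(tert-butyldiphenylsilyl)oxy]hex-2-enal
Conditions: 3 (4 equiv), second-generation Ru isopropoxybenzylidene/NHC metathesis catalyst (3 mol %), CH2Cl2, 40 °C
Reagents that add atoms: none
Why: Olefin cross-metathesis of a terminal alkene with crotonaldehyde should give the (E)-enal selectively, with propene leaving as a gas.

Step 3
Reactants: 4 (E)-6-[(tert-butyldiphenylsilyl)oxy]hex-2-enal; 5 2-methoxypropene
Product: 7 (4R,5E)-9-[(tert-butyldiphenylsilyl)oxy]-4-hydroxynon-5-en-2-one, via enol ether adduct 6 (not isolated)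
Conditions: 5 (excess), Ti(OiPr)4/binaphthyl-derived tridentate Schiff-base ligand/3,5-di-tert-butylsalicylic acid (5 mol %), Et2O, 0 °C; then 1 M aq. HCl, Et2O, 0 °C
Reagents that add atoms: water, O
Why: Ti(IV)-catalysed enantioselective ene-type (Mukaiyama-like) aldol addition of 2-methoxypropene, a catalytic acetone aldol known for conjugated aldehydes; the chiral Ti complex sets the carbinol centre (R) by 1,2-addition, and mild acid hydrolyses enol ether 6 to the methyl ketone.

Step 4
Reactants: 7 (4R,5E)-9-[(tert-butyldiphenylsilyl)oxy]-4-hydroxynon-5-en-2-one; 8 (E)-4-bromobut-2-enoic acid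
Product: 9 (4R,5E)-9-[(tert-butyldiphenylsilyl)oxy]-2-oxonon-5-en-4-yl (2E)-4-bromobut-2-enoate
Conditions: DCC, DMAP (5 mol %), CH2Cl2, −20 to 0 °C
Reagents that add atoms: none
Why: Steglich esterification of the secondary allylic alcohol; low temperature and catalytic DMAP should avoid β-elimination of the β-acyloxy ketone and N-alkylation by the allylic bromide.

Step 5
Reactants: 9 (4R,5E)-9-[(tert-butyldiphenylsilyl)oxy]-2-oxonon-5-en-4-yl (2E)-4-bromobut-2-enoate
Product: 10 (3RS,4S,6R)-6-{(1E)-5-[(tert-butyldiphenylsilyl)oxy]pent-1-en-1-yl}-4-hydroxy-4-methyl-3-vinyltetrahydro-2H-pyran-2-one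
Conditions: SmI2 (2.3 equiv), THF, −78 °C; aq. NH4Cl
Reagents that add atoms: none
Why: SmI2-mediated intramolecular (vinylogous) Reformatsky reaction: reduction of the allylic bromide gives a Sm(III) dienolate that attacks the methyl ketone through its α-carbon (six- rather than eight-membered ring); in the Sm-bridged bicyclic chair the ketone oxygen is axial and the C6 alkenyl group equatorial, so the new hydroxyl should be trans to the alkenyl group (4S from 6R), while the C3 configuration is irrelevant.

Step 6
Reactants: 10 (3RS,4S,6R)-6-{(1E)-5-[(tert-butyldiphenylsilyl)oxy]pent-1-en-1-yl}-4-hydroxy-4-methyl-3-vinyltetrahydro-2H-pyran-2-one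
Product: 13 (1R,2R,6S)-2-{3-[(tert-butyldiphenylsilyl)oxy]propyl}-6-methyl-6-[(triethylsilyl)oxy]-1-vinylcyclohex-3-ene-1-carboxylic acid, via dienyl ketene acetal 11 (not isolated), via silyl ester 12 (not isolated)
Conditions: TESOTf (3 equiv), Et3N (5 equiv), CH2Cl2, −78 to 0 °C; solvent exchange to toluene, 110 °C; then MeOH–H2O, AcOH (cat.), rt
Reagents that add atoms: triethylsilyl trifluoromethanesulfonate (TESOTf), CC[Si](CC)(CC)OS(=O)(=O)C(F)(F)F
Why: TESOTf/Et3N silylates the tertiary alcohol and soft-enolises the doubly activated C3–H (α to the carbonyl and allylic) to the 6-silyloxy-5-vinyl-3,4-dihydro-2H-pyran 11, an O-allyl silyl ketene acetal, which on heating undergoes the ester-enolate (Ireland-type) Claisen rearrangement of a lactone, the known ring contraction of 6-alkenyl δ-lactone ketene acetals to cyclohex-3-enecarboxylic acids. The carbocycle is closed by sigmatropic formation of the C1–C2 σ-bond while the lactone C–O bond breaks, and because the ketene acetal double bond is endocyclic the six-atom array is held in a bicyclo[2.2.2]-like boat. C1 (quaternary): the new bond forms on the lactone face that carries the alkenyl group, which is trans to the C4 silyloxy group, so the carboxyl ends cis to the C6 oxygen and the vinyl group cis to the C6 methyl. C2: in the boat the (E)-olefin places its alkyl chain on the carboxyl side and its hydrogen under C6, so the silyloxypropyl arm ends cis to the carboxyl. The original carbinol carbon becomes sp2 (ring C4), so chirality passes from the one catalyst-set centre to C1 and C2, and both C3 epimers of 10 converge on the single ketene acetal 11. The step needs O-silylation without loss of the β-silyloxy group (secured by non-basic soft enolisation and immediate trapping) and reaction at the α-carbon only (the vinylogous terminus cannot reach the allyl unit). Formation of the C=O bond drives the congested quaternary centre, and mild methanolysis frees the acid while the tertiary TES ether stays.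

Step 7
Reactants: 13 (1R,2R,6S)-2-{3-[(tert-butyldiphenylsilyl)oxy]propyl}-6-methyl-6-[(triethylsilyl)oxy]-1-vinylcyclohex-3-ene-1-carboxylic acid
Product: 14 iodo-γ-lactone of 13: 4-iodo-2-methyl-8-{3-[(tert-butyldiphenylsilyl)oxy]propyl}-2-[(triethylsilyl)oxy]-1-vinyl-6-oxabicyclo[3.2.1]octan-7-one (lactone O on ring C3 cis to the carboxyl carbon, I on ring C4 trans to that O; C1, C2, C6 as in 13)
Conditions: I2, NaHCO3, MeCN–H2O, 0 °C, dark
Reagents that add atoms: iodine, II
Why: Kinetic iodolactonisation of a γ,δ-unsaturated acid (5-exo attack of the carboxylate at C3 anti to the iodonium ion) puts oxygen regiospecifically on C3; the vinyl group would need 4-exo closure and should not compete, and both new centres are removed later.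

Step 8
Reactants: 14 iodo-γ-lactone
Product: 15 2-methyl-8-{3-[(tert-butyldiphenylsilyl)oxy]propyl}-2-[(triethylsilyl)oxy]-1-vinyl-6-oxabicyclo[3.2.1]octan-7-one (C1, C2, C6 of the carbocycle as in 13)
Conditions: Bu3SnH, AIBN (cat.), toluene, 80 °C
Reagents that add atoms: none
Why: Radical chain deiodination; the neopentyl vinyl group and the lactone are inert to the stannyl radical under these conditions.

Step 9
Reactants: 16 (5E)-6,10-dimethylundeca-5,9-dien-2-one ((E)-geranylacetone)
Product: 18 (5E)-6,10-dimethylundeca-5,9-dien-1-yne, via enol phosphate 17 (not isolated)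
Conditions: LDA (1.1 equiv), THF, −78 °C; ClP(O)(OEt)2; then LDA (2.3 equiv), −78 °C to rt
Reagents that add atoms: none
Why: Kinetic enolisation at the methyl group, O-phosphorylation and base-induced elimination of the enol phosphate give the terminal alkyne in one pot; the 5E olefin is not touched.

Step 10
Reactants: 18 (5E)-6,10-dimethylundeca-5,9-dien-1-yne
Product: 20 (1E,5E)-1-iodo-2,6,10-trimethylundeca-1,5,9-triene, via alkenylalane 19 (not isolated)
Conditions: Me3Al, Cp2ZrCl2 (cat.), CH2Cl2, 0 °C to rt; then I2, THF, −30 °C
Reagents that add atoms: trimethylaluminium, C[Al](C)C; iodine, II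
Why: Zr-catalysed carboalumination (syn methylalumination of the terminal alkyne) followed by iodinolysis with retention gives the (E)-2-methyl-1-iodoalkene.

Step 11
Reactants: 15 bridged vinyl lactone; 20 (1E,5E)-1-iodo-2,6,10-trimethylundeca-1,5,9-triene
Product: 22 2-methyl-8-{3-[(tert-butyldiphenylsilyl)oxy]propyl}-2-[(triethylsilyl)oxy]-1-[(3E,7E)-4,8,12-trimethyltrideca-3,7,11-trien-1-yl]-6-oxabicyclo[3.2.1]octan-7-one, via alkylborane 21 (not isolated)
Conditions: 9-BBN, THF, rt; then 20, Pd(dppf)Cl2 (5 mol %), AsPh3, Cs2CO3, DMF–H2O, rt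
Reagents that add atoms: none
Why: Anti-Markovnikov hydroboration of the only olefin and B-alkyl Suzuki–Miyaura coupling with retention of the alkenyl iodide geometry create the 3E olefin and complete the chain; lactone and silyl ethers tolerate both stages.

Step 12
Reactants: 22 bridged lactone with the complete chain
Product: 23 diol: ring C1 hydroxymethyl, ring C3 hydroxyl cis to it, C6 OTES, C2 3-(TBDPS-oxy)propyl, C1 homofarnesyl (C1, C2, C6 as in the target)
Conditions: LiAlH4, THF, 0 °C
Reagents that add atoms: none
Why: Hydride reduction of the γ-lactone reveals the C1 hydroxymethyl group and the C3 secondary alcohol; silyl ethers and trisubstituted olefins are inert.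

Step 13
Reactants: 23 diol; 24 2-(diethoxyphosphoryl)propanoic acid
Product: 25 mono-ester: the C1 hydroxymethyl group of 23 acylated as its 2-(diethoxyphosphoryl)propanoate (mixture at the phosphonate α-carbon), C3–OH free
Conditions: 24 (1.05 equiv), DCC, DMAP (cat.), CH2Cl2, −20 to 0 °C
Reagents that add atoms: none
Why: Carbodiimide esterification; the primary hydroxyl should react before the secondary C3 hydroxyl, which is flanked by the branched C2.

Step 14
Reactants: 25 hydroxy phosphonate ester
Product: 26 keto phosphonate: the C3 ketone of 25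
Conditions: DMP, CH2Cl2, rt
Reagents that add atoms: none
Why: Dess–Martin oxidation of the secondary alcohol under near-neutral conditions, which should leave the C2 centre next to the new ketone unepimerised.

Step 15
Reactants: 26 keto phosphonate
Product: 27 5,9-dimethyl-10-{3-[(tert-butyldiphenylsilyl)oxy]propyl}-9-[(triethylsilyl)oxy]-1-[(3E,7E)-4,8,12-trimethyltrideca-3,7,11-trien-1-yl]-3-oxabicyclo[4.3.1]dec-5-en-4-one (seven-membered unsaturated lactone spanning ring C1 and C3)
Conditions: LiCl, DBU, MeCN (5 mM), rt to 50 °C
Reagents that add atoms: none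
Why: Intramolecular Horner–Wadsworth–Emmons reaction under mild LiCl/amine conditions closes the seven-membered lactone; the ester tether forces the carbonyl carbon syn to C2, so the geometry of the tetrasubstituted olefin is fixed by the ring, and the weak base limits enolisation toward C2.

Step 16
Reactants: 27 bis-silylated unsaturated lactone
Product: 28 9-hydroxy-10-(3-hydroxypropyl)-5,9-dimethyl-1-[(3E,7E)-4,8,12-trimethyltrideca-3,7,11-trien-1-yl]-3-oxabicyclo[4.3.1]dec-5-en-4-one
Conditions: TBAF, AcOH, THF, rt
Reagents that add atoms: none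
Why: Fluoride removes both silyl ethers; buffering with AcOH should suppress alkoxide-driven translactonisation and oxa-Michael addition, and a translactonised isomer would give the same product in step 17.

Step 17
Reactants: 28 dihydroxy unsaturated lactone
Product: 29 (2Z)-2-[(2R,3S,4S)-4-hydroxy-3-(hydroxymethyl)-2-(3-hydroxypropyl)-4-methyl-3-[(3E,7E)-4,8,12-trimethyltrideca-3,7,11-trien-1-yl]cyclohexylidene]propanal (target)
Conditions: DIBAL-H (5 equiv), CH2Cl2, −78 °C; aq. potassium sodium tartrate
Reagents that add atoms: none
Why: Partial reduction of the lactone at low temperature gives the aluminium hemiacetal, which on work-up should open to the conjugated hydroxy-enal; the olefin is not touched, so the ring-enforced Z geometry is kept.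

## Compound list

1 | pent-4-en-1-ol | C=CCCCO | starting material
2 | tert-butyl(pent-4-en-1-yloxy)diphenylsilane | C=CCCCO[Si](c1ccccc1)(c1ccccc1)C(C)(C)C | intermediate
3 | (E)-but-2-enal | C/C=C/C=O | starting material
4 | (E)-6-[(tert-butyldiphenylsilyl)oxy]hex-2-enal | O=C/C=C/CCCO[Si](c1ccccc1)(c1ccccc1)C(C)(C)C | intermediate
5 | 2-methoxypropene | COC(C)=C | starting material
6 | (4R,5E)-9-[(tert-butyldiphenylsilyl)oxy]-2-methoxynona-1,5-dien-4-ol (enol ether adduct, not isolated) | COC(=C)C[C@@H](O)/C=C/CCCO[Si](c1ccccc1)(c1ccccc1)C(C)(C)C | intermediate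
7 | (4R,5E)-9-[(tert-butyldiphenylsilyl)oxy]-4-hydroxynon-5-en-2-one | CC(=O)C[C@@H](O)/C=C/CCCO[Si](c1ccccc1)(c1ccccc1)C(C)(C)C | intermediate
8 | (E)-4-bromobut-2-enoic acid | OC(=O)/C=C/CBr | starting material
9 | (4R,5E)-9-[(tert-butyldiphenylsilyl)oxy]-2-oxonon-5-en-4-yl (2E)-4-bromobut-2-enoate | CC(=O)C[C@@H](OC(=O)/C=C/CBr)/C=C/CCCO[Si](c1ccccc1)(c1ccccc1)C(C)(C)C | intermediate
10 | (3RS,4S,6R)-6-{(1E)-5-[(tert-butyldiphenylsilyl)oxy]pent-1-en-1-yl}-4-hydroxy-4-methyl-3-vinyltetrahydro-2H-pyran-2-one | C=CC1C(=O)O[C@@H](/C=C/CCCO[Si](c2ccccc2)(c2ccccc2)C(C)(C)C)C[C@]1(C)O | intermediate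
11 | (2R,4S)-2-{(1E)-5-[(tert-butyldiphenylsilyl)oxy]pent-1-en-1-yl}-4-methyl-4,6-bis[(triethylsilyl)oxy]-5-vinyl-3,4-dihydro-2H-pyran (dienyl ketene acetal, not isolated) | C=CC1=C(O[Si](CC)(CC)CC)O[C@@H](/C=C/CCCO[Si](c2ccccc2)(c2ccccc2)C(C)(C)C)C[C@]1(C)O[Si](CC)(CC)CC | intermediate
12 | triethylsilyl (1R,2R,6S)-2-{3-[(tert-butyldiphenylsilyl)oxy]propyl}-6-methyl-6-[(triethylsilyl)oxy]-1-vinylcyclohex-3-ene-1-carboxylate (silyl ester, not isolated) | C=C[C@@]1(C(=O)O[Si](CC)(CC)CC)[C@H](CCCO[Si](c2ccccc2)(c2ccccc2)C(C)(C)C)C=CC[C@]1(C)O[Si](CC)(CC)CC | intermediate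
13 | (1R,2R,6S)-2-{3-[(tert-butyldiphenylsilyl)oxy]propyl}-6-methyl-6-[(triethylsilyl)oxy]-1-vinylcyclohex-3-ene-1-carboxylic acid | C=C[C@@]1(C(=O)O)[C@H](CCCO[Si](c2ccccc2)(c2ccccc2)C(C)(C)C)C=CC[C@]1(C)O[Si](CC)(CC)CC | intermediate
14 | 4-iodo-2-methyl-8-{3-[(tert-butyldiphenylsilyl)oxy]propyl}-2-[(triethylsilyl)oxy]-1-vinyl-6-oxabicyclo[3.2.1]octan-7-one (iodo-γ-lactone, I trans to lactone O) | C=C[C@@]12C(=O)O[C@@H]([C@H]1CCCO[Si](c3ccccc3)(c4ccccc4)C(C)(C)C)[C@@H](I)C[C@]2(C)O[Si](CC)(CC)CC | intermediate
15 | 2-methyl-8-{3-[(tert-butyldiphenylsilyl)oxy]propyl}-2-[(triethylsilyl)oxy]-1-vinyl-6-oxabicyclo[3.2.1]octan-7-one | C=C[C@@]12C(=O)O[C@@H]([C@H]1CCCO[Si](c3ccccc3)(c4ccccc4)C(C)(C)C)CC[C@]2(C)O[Si](CC)(CC)CC | intermediate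
16 | (5E)-6,10-dimethylundeca-5,9-dien-2-one | CC(C)=CCC/C(C)=C/CCC(C)=O | starting material
17 | (5E)-6,10-dimethylundeca-1,5,9-trien-2-yl diethyl phosphate (enol phosphate, not isolated) | CC(C)=CCC/C(C)=C/CCC(=C)OP(=O)(OCC)OCC | intermediate
18 | (5E)-6,10-dimethylundeca-5,9-dien-1-yne | CC(C)=CCC/C(C)=C/CCC#C | intermediate
19 | dimethyl[(1E,5E)-2,6,10-trimethylundeca-1,5,9-trien-1-yl]alane (not isolated) | CC(C)=CCC/C(C)=C/CC/C(C)=C/[Al](C)C | intermediate
20 | (1E,5E)-1-iodo-2,6,10-trimethylundeca-1,5,9-triene | CC(C)=CCC/C(C)=C/CC/C(C)=C/I | intermediate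
21 | B-alkyl-9-BBN adduct of 15 (boron on the terminal carbon of the former vinyl group, not isolated) | B1(C2CCCC1CCC2)CC[C@@]12C(=O)O[C@@H]([C@H]1CCCO[Si](c3ccccc3)(c4ccccc4)C(C)(C)C)CC[C@]2(C)O[Si](CC)(CC)CC | intermediate
22 | 2-methyl-8-{3-[(tert-butyldiphenylsilyl)oxy]propyl}-2-[(triethylsilyl)oxy]-1-[(3E,7E)-4,8,12-trimethyltrideca-3,7,11-trien-1-yl]-6-oxabicyclo[3.2.1]octan-7-one | CC(C)=CCC/C(C)=C/CC/C(C)=C/CC[C@@]12C(=O)O[C@@H]([C@H]1CCCO[Si](c3ccccc3)(c4ccccc4)C(C)(C)C)CC[C@]2(C)O[Si](CC)(CC)CC | intermediate
23 | diol: C1 hydroxymethyl, C3 hydroxyl (cis), C6 OTES, C2 3-(TBDPS-oxy)propyl, C1 homofarnesyl | CC(C)=CCC/C(C)=C/CC/C(C)=C/CC[C@@]1(CO)[C@H](CCCO[Si](c2ccccc2)(c3ccccc3)C(C)(C)C)[C@H](O)CC[C@]1(C)O[Si](CC)(CC)CC | intermediate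
24 | 2-(diethoxyphosphoryl)propanoic acid | CCOP(=O)(OCC)C(C)C(=O)O | starting material
25 | C1-CH2 2-(diethoxyphosphoryl)propanoate of diol 23 | CC(C)=CCC/C(C)=C/CC/C(C)=C/CC[C@@]1(COC(=O)C(C)P(=O)(OCC)OCC)[C@H](CCCO[Si](c2ccccc2)(c3ccccc3)C(C)(C)C)[C@H](O)CC[C@]1(C)O[Si](CC)(CC)CC | intermediate
26 | C3 ketone of 25 (keto phosphonate) | CC(C)=CCC/C(C)=C/CC/C(C)=C/CC[C@@]1(COC(=O)C(C)P(=O)(OCC)OCC)[C@H](CCCO[Si](c2ccccc2)(c3ccccc3)C(C)(C)C)C(=O)CC[C@]1(C)O[Si](CC)(CC)CC | intermediate
27 | 5,9-dimethyl-10-{3-[(tert-butyldiphenylsilyl)oxy]propyl}-9-[(triethylsilyl)oxy]-1-[(3E,7E)-4,8,12-trimethyltrideca-3,7,11-trien-1-yl]-3-oxabicyclo[4.3.1]dec-5-en-4-one | CC(C)=CCC/C(C)=C/CC/C(C)=C/CC[C@@]12COC(=O)/C(C)=C(\[C@H]1CCCO[Si](c3ccccc3)(c4ccccc4)C(C)(C)C)CC[C@]2(C)O[Si](CC)(CC)CC | intermediate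
28 | 9-hydroxy-10-(3-hydroxypropyl)-5,9-dimethyl-1-[(3E,7E)-4,8,12-trimethyltrideca-3,7,11-trien-1-yl]-3-oxabicyclo[4.3.1]dec-5-en-4-one | CC(C)=CCC/C(C)=C/CC/C(C)=C/CC[C@@]12COC(=O)/C(C)=C(\[C@H]1CCCO)CC[C@]2(C)O | intermediate
29 | (2Z)-2-[(2R,3S,4S)-4-hydroxy-3-(hydroxymethyl)-2-(3-hydroxypropyl)-4-methyl-3-[(3E,7E)-4,8,12-trimethyltrideca-3,7,11-trien-1-yl]cyclohexylidene]propanal | CC(C)=CCC/C(C)=C/CC/C(C)=C/CC[C@@]1(CO)[C@H](CCCO)/C(=C(/C)C=O)CC[C@]1(C)O | target

## Step count and least certain steps

Total step count: 17. Longest linear sequence: 15 (steps 1–8 and 11–17); steps 9–10 form the convergent side-chain fragment.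

**Step 6 (key step).** Most likely failure: loss of the C4 silyloxy group by elimination during enolisation, or desilylation and decomposition of the ketene acetal if the shift through the crowded boat is slow. Fallback without any enolate, at the aldehyde oxidation level: starting from 10, silylation of the tertiary alcohol gives the triethylsilyl ether lactone F1, DIBAL-H reduction gives the lactol F2, and dehydration (MsCl, Et3N) gives the 5-vinyl-3,4-dihydro-2H-pyran dienyl ether F3. Thermal Claisen ring contraction of this neutral enol ether (sealed tube, about 180 °C) through the same boat should give the cyclohexenecarbaldehyde F4, and chlorite oxidation returns to the route at 13.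

**Step 5.** Most likely failure: protonation of the samarium dienolate without cyclisation, reaction through its γ-carbon, or weaker 1,3-induction than with simple bromoacetates. Fallback through the directly precedented bromoacetate class: starting from 7, acylation with bromoacetyl bromide gives the bromoacetate F5, and SmI2 cyclisation gives the (4S,6R)-4-hydroxy-4-methyl lactone F6. Aldol addition of its dianion to acetaldehyde gives the hydroxyethyl lactone F7, and selective mesylation–elimination of the secondary alcohol gives the α-ethylidene lactone F8. γ-Deprotonation and silylation of F8 gives the same dienyl ketene acetal, so the route is rejoined at 11.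

**Step 13.** Most likely failure: acylation of the secondary C3 hydroxyl or of both hydroxyls. Fallback that removes the competition: starting from 23, an Oppenauer oxidation (which oxidises secondary alcohols in preference to primary ones and spares the polyene) gives the hydroxy ketone F9, and carbodiimide coupling of its only remaining free primary hydroxyl with 24 returns to the route at 26.

**Step 15.** Most likely failure: slow addition of the α-methyl phosphonate carbanion to the hindered α-branched ketone, allowing enolisation toward C2 (epimerisation) or oligomerisation. Fallback by a reductive aldol–dehydration: starting from 23, selective acylation with 2-bromopropanoyl bromide gives the bromo ester F10, Dess–Martin oxidation gives the keto bromo ester F11, and an intramolecular SmI2 Reformatsky reaction gives the bridged β-hydroxy lactone F12. Dehydration of its tertiary alcohol with the Burgess reagent returns to the route at 27, the ring again enforcing the olefin geometry.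

**Step 17.** Most likely failure: collapse of the aluminium hemiacetal at low temperature followed by over-reduction to the allylic alcohol, or conjugate reduction. Fallback: starting from 28, complete reduction with LiAlH4 gives the tetraol F13, and MnO2, which oxidises only the allylic primary alcohol, returns to the route at 29.

## Further compounds

F1 | step 6 | (3RS,4S,6R)-6-{(1E)-5-[(tert-butyldiphenylsilyl)oxy]pent-1-en-1-yl}-4-methyl-4-[(triethylsilyl)oxy]-3-vinyltetrahydro-2H-pyran-2-one | C=CC1C(=O)O[C@@H](/C=C/CCCO[Si](c2ccccc2)(c2ccccc2)C(C)(C)C)C[C@]1(C)O[Si](CC)(CC)CC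
F2 | step 6 | corresponding lactol (tetrahydro-2H-pyran-2-ol) | C=CC1C(O)O[C@@H](/C=C/CCCO[Si](c2ccccc2)(c2ccccc2)C(C)(C)C)C[C@]1(C)O[Si](CC)(CC)CC
F3 | step 6 | (2R,4S)-2-{(1E)-5-[(tert-butyldiphenylsilyl)oxy]pent-1-en-1-yl}-4-methyl-4-[(triethylsilyl)oxy]-5-vinyl-3,4-dihydro-2H-pyran | C=CC1=CO[C@@H](/C=C/CCCO[Si](c2ccccc2)(c2ccccc2)C(C)(C)C)C[C@]1(C)O[Si](CC)(CC)CC
F4 | step 6 | (1R,2R,6S)-2-{3-[(tert-butyldiphenylsilyl)oxy]propyl}-6-methyl-6-[(triethylsilyl)oxy]-1-vinylcyclohex-3-ene-1-carbaldehyde | C=C[C@@]1(C=O)[C@H](CCCO[Si](c2ccccc2)(c2ccccc2)C(C)(C)C)C=CC[C@]1(C)O[Si](CC)(CC)CC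
F5 | step 5 | (4R,5E)-9-[(tert-butyldiphenylsilyl)oxy]-2-oxonon-5-en-4-yl bromoacetate | CC(=O)C[C@@H](OC(=O)CBr)/C=C/CCCO[Si](c1ccccc1)(c1ccccc1)C(C)(C)C
F6 | step 5 | (4S,6R)-6-{(1E)-5-[(tert-butyldiphenylsilyl)oxy]pent-1-en-1-yl}-4-hydroxy-4-methyltetrahydro-2H-pyran-2-one | C1C(=O)O[C@@H](/C=C/CCCO[Si](c2ccccc2)(c2ccccc2)C(C)(C)C)C[C@]1(C)O
F7 | step 5 | 3-(1-hydroxyethyl) derivative of F6 | CC(O)C1C(=O)O[C@@H](/C=C/CCCO[Si](c2ccccc2)(c2ccccc2)C(C)(C)C)C[C@]1(C)O
F8 | step 5 | 3-ethylidene derivative of F6 | CC=C1C(=O)O[C@@H](/C=C/CCCO[Si](c2ccccc2)(c2ccccc2)C(C)(C)C)C[C@]1(C)O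
F9 | step 13 | hydroxy ketone: C3 ketone of diol 23 with free C1 hydroxymethyl | CC(C)=CCC/C(C)=C/CC/C(C)=C/CC[C@@]1(CO)[C@H](CCCO[Si](c2ccccc2)(c3ccccc3)C(C)(C)C)C(=O)CC[C@]1(C)O[Si](CC)(CC)CC
F10 | step 15 | C1-CH2 2-bromopropanoate of diol 23 | CC(C)=CCC/C(C)=C/CC/C(C)=C/CC[C@@]1(COC(=O)C(C)Br)[C@H](CCCO[Si](c2ccccc2)(c3ccccc3)C(C)(C)C)[C@H](O)CC[C@]1(C)O[Si](CC)(CC)CC
F11 | step 15 | C3 ketone of F10 | CC(C)=CCC/C(C)=C/CC/C(C)=C/CC[C@@]1(COC(=O)C(C)Br)[C@H](CCCO[Si](c2ccccc2)(c3ccccc3)C(C)(C)C)C(=O)CC[C@]1(C)O[Si](CC)(CC)CC
F12 | step 15 | bridged β-hydroxy lactone (6-hydroxy-3-oxabicyclo[4.3.1]decan-4-one, hydrate of 27 across the olefin) | CC(C)=CCC/C(C)=C/CC/C(C)=C/CC[C@@]12COC(=O)C(C)C(O)([C@H]1CCCO[Si](c3ccccc3)(c4ccccc4)C(C)(C)C)CC[C@]2(C)O[Si](CC)(CC)CC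
F13 | step 17 | tetraol: (2Z)-allylic alcohol corresponding to 29 | CC(C)=CCC/C(C)=C/CC/C(C)=C/CC[C@@]1(CO)[C@H](CCCO)/C(=C(/C)CO)CC[C@]1(C)O
A1 | alternative 1 | methyl 8-oxo-1,4-dioxaspiro[4.5]dec-6-ene-7-carboxylate | COC(=O)C1=CC2(OCCO2)CCC1=O
A2 | alternative 1 | trans conjugate-addition/alkylation keto ester (C1 CO2Me and homofarnesyl, C2 silyloxypropyl, C3 ketal, C6 ketone) | CC(C)=CCC/C(C)=C/CC/C(C)=C/CC[C@@]1(C(=O)OC)[C@H](CCCO[Si](c2ccccc2)(c3ccccc3)C(C)(C)C)C2(OCCO2)CCC1=O
A3 | alternative 2 | trans-6-allyl-(S)-carvone | CC1=CC[C@H](C(C)=C)[C@@H](CC=C)C1=O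
A4 | alternative 2 | (tributylstannyl)methyl ether of the transposed cyclohexenol carrying the homofarnesyl chain | CC(C)=CCC/C(C)=C/CC/C(C)=C/CCC1=C(C)[C@@H](OC[Sn](CCCC)(CCCC)CCCC)C[C@H](C(C)=C)[C@H]1CC=C
A5 | alternative 3 | 1,7,9-decatrien-3-one with C6 silyloxy/methyl and a 7-(2-PMB-oxyethyl) group | C=CC(=O)CC[C@](C)(O[Si](CC)(CC)CC)/C(CCOCc1ccc(OC)cc1)=C/C=C
A6 | alternative 3 | cis-fused octalone cycloadduct | O=C1CC[C@](C)(O[Si](CC)(CC)CC)[C@]2(CCOCc3ccc(OC)cc3)C=CCC[C@H]12
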